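## Retrosynthetic overview

1. Feature used: ring B is the ten-membered oxacycle O–C3–C4–C5–C6–C7–C8–C9–C10–C11; C5 is allylic to the C6=C7 alkene that later becomes the epoxide, and C4 is α to C3, which can be carried as a lactone carbonyl on the tertiary C11 oxygen of ring A.
2. Target ⇐ C6=C7 alkene (Shi epoxidation) ⇐ C3 aldehyde and alcohol (Wittig, oxidation) ⇐ exocyclic C3 enol ether (DMDO, then AlMe3) ⇐ ten-membered lactone (Tebbe) ⇐ 4-sulfonyl lactone (aluminium amalgam).
3. Ring B ⇐ C4–C5 bond: palladium π-allyl alkylation of the C11 (phenylsulfonyl)acetate by its own E allylic methyl carbonate.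
4. Precursor ⇐ esterification, carbonate formation, DIBAL reduction and Horner–Wadsworth–Emmons extension of the C7 ketone; ring A (C10, C11, C14) ⇐ enantioselective bromonium cyclisation of geranylacetone.
5. Order of ring formation: ring A (step 1), ring B (step 6), oxirane (step 12).

Key step: step 6

Remark: locants are those of geranyllinalool (C1=C2 vinyl, C3 ether carbon, C6/C7 epoxide, ring A = C10–C15); hydroxy ketone 3 is written open-chain although it equilibrates with its cyclic hemiketal, and lactone 10 is carried as a mixture of C4 epimers.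

Remark: the face selectivities in ring B (steps 9 and 12) rest on a trans-fused chair model of rings A and B and are working hypotheses to be confirmed by NOE on 14 and 17.

## Route

Step 1
Reactants: 1 geranylacetone
Product: 3 4-[(1S,3S,6S)-3-bromo-6-hydroxy-2,2,6-trimethylcyclohexyl]butan-2-one, via bicyclic bromo enol ether 2 (not isolated)
Conditions: DBDMH (1.1 equiv), chiral 3,3′-bis(2,4,6-triisopropylphenyl)-BINOL N-triflyl thiophosphoramide (10 mol %), toluene/CH2Cl2, −78 °C; then 0.5 M aq. HCl, THF, 0 °C
Reagents that add atoms: 1,3-dibromo-5,5-dimethylhydantoin (DBDMH), CC1(C)N(Br)C(=O)N(Br)C1=O; water, O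
Why: Proposed new method: the Lewis-basic P=S group of the chiral thiophosphoramide should take Br+ from DBDMH and pass it to one face of the terminal, most electron-rich C14=C15 alkene; the C10=C11 alkene then adds anti through a chair transition state (fixing C10 and C11 relative to C14, Br equatorial, trans ring fusion) and the ketone oxygen traps the C11 cation to give enol ether 2, which dilute acid hydrolyses to 3; the closest known reaction types are the same catalyst/DBDMH bromocyclisation of homogeranyl arenes and the racemic bromonium cyclisation of geranylacetone, and the catalyst antipode that leads to the (14S) series has to be assigned in the first run.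

Step 2
Reactants: 3 hydroxy ketone; 4 triethyl phosphonoacetate
Product: 5 ethyl (2E)-5-[(1S,3S,6S)-3-bromo-6-hydroxy-2,2,6-trimethylcyclohexyl]-3-methylpent-2-enoate
Conditions: 4 (1.5 equiv), NaH (1.4 equiv), THF, 0 °C; then 3, 0 → 50 °C; chromatographic removal of the 6Z ester
Reagents that add atoms: triethyl phosphonoacetate (4), CCOC(=O)CP(=O)(OCC)OCC
Why: Horner–Wadsworth–Emmons olefination of the methyl ketone by the preformed sodium phosphonate, which is too weak a base to deprotonate the tertiary alcohol or eliminate HBr; the E isomer (C8 trans to the ester) is expected to predominate and the minor Z ester is removed here so that only E material goes on.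

Step 3
Reactants: 5 hydroxy enoate
Product: 6 (1S,2S,4S)-4-bromo-2-[(3E)-5-hydroxy-3-methylpent-3-en-1-yl]-1,3,3-trimethylcyclohexan-1-ol
Conditions: i-Bu2AlH (3.5 equiv), CH2Cl2, −78 °C; aq. KNaC4H4O6 work-up
Reagents that add atoms: none
Why: DIBAL 1,2-reduction of the α,β-unsaturated ester to the allylic alcohol at low temperature should leave the alkene geometry, the secondary bromide and the tertiary alcohol untouched.

Step 4
Reactants: 6 diol
Product: 7 (2E)-5-[(1S,3S,6S)-3-bromo-6-hydroxy-2,2,6-trimethylcyclohexyl]-3-methylpent-2-en-1-yl methyl carbonate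
Conditions: ClCO2Me (1.2 equiv), pyridine, CH2Cl2, 0 °C
Reagents that add atoms: methyl chloroformate, COC(=O)Cl
Why: Acylation with methyl chloroformate/pyridine is selective for the primary allylic alcohol, since the hindered tertiary C11 alcohol should not react at 0 °C.

Step 5
Reactants: 7 hydroxy carbonate; 8 (phenylsulfonyl)acetic acid
Product: 9 (1S,2S,4S)-4-bromo-2-[(3E)-5-(methoxycarbonyloxy)-3-methylpent-3-en-1-yl]-1,3,3-trimethylcyclohexyl (phenylsulfonyl)acetate
Conditions: 8, DCC, DMAP (cat.), CH2Cl2, 0 °C → rt
Reagents that add atoms: (phenylsulfonyl)acetic acid (8), OC(=O)CS(=O)(=O)c1ccccc1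
Why: Carbodiimide (Steglich-type) esterification; DCC-activated C–H acidic acids of this kind acylate even tertiary alcohols, as malonate half-esters do, and the allylic carbonate is inert to DCC/DMAP.

Step 6
Reactants: 9 sulfonylacetate allylic carbonate
Product: 10 ten-membered ring-B lactone bearing 4-phenylsulfonyl (6E; C4 epimers)
Conditions: Pd(PPh3)4 (10 mol %), THF, 65 °C, syringe-pump addition of 9 over 12 h (final 2 mM)
Reagents that add atoms: none
Why: Zerovalent palladium ionises the C5 methyl carbonate of 9 to a syn η3-allylpalladium complex spanning C5–C7, and the methoxide released with CO2 deprotonates the (phenylsulfonyl)acetate at C4, so no external base is needed. The soft C4 carbanion then attacks the allyl unit on the face opposite to palladium (Tsuji–Trost allylic alkylation; closest known reaction type: palladium-catalysed cyclisation of ω-(phenylsulfonyl)acetoxy allylic esters to medium and large lactones, ten-membered ones included). Ring B closes in the endo mode by attack at the primary C5 terminus, which places the whole allyl unit inside the new ten-membered lactone ring (endocyclic C6=C7); attack at the fully substituted C7 terminus would give an eight-membered ring with a quaternary centre and is disfavoured sterically. The only new stereocentre, C4, forms as a mixture of epimers and is erased in step 7, while the ring-A centres are not touched. The E alkene follows from the E carbonate: the syn complex keeps the C8 chain trans to C5, and syn/anti exchange would need an η1 bond at tertiary C7, so capture should be faster than isomerisation. Ring closure has to outrun intermolecular alkylation, which slow addition at high dilution and the gauche, trans-diequatorial placement of the C9 chain and the C11 ester oxygen on the ring-A chair should secure.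

Step 7
Reactants: 10 sulfonyl lactone
Product: 11 ten-membered ring-B lactone (6E,10S,11S,14S; C4H2)
Conditions: aluminium amalgam (Al/Hg), THF/H2O 9:1, 0 °C → rt
Reagents that add atoms: none
Why: Reductive desulfonylation of the α-sulfonyl ester by aluminium amalgam (electron transfer, then protonation of the ester enolate) removes the C4 stereocentre without reducing the unactivated secondary bromide, the alkene or the lactone.

Step 8
Reactants: 11 lactone
Product: 12 exocyclic enol ether (C3=CH2) of ring B
Conditions: Cp2Ti(μ-Cl)(μ-CH2)AlMe2 (Tebbe reagent), pyridine, THF/toluene, −40 → 0 °C; aq. NaOH quench, basic alumina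
Reagents that add atoms: Tebbe reagent (μ-chloro bridge written with formal charges on Al and Cl), C[Al-]1(C)C[Ti](C2C=CC=C2)(C2C=CC=C2)[Cl+]1
Why: Tebbe methylenation (titanocene methylidene, [2+2] then cycloreversion) turns the lactone carbonyl into the enol ether without ionising the tertiary C11–O bond, and the low temperature avoids a Cope shift of the 1,5-diene CH2=C3–C4–C5–C6=C7.

Step 9
Reactants: 12 exocyclic enol ether
Product: 14 (3R)-3-(hydroxymethyl)-3-methyl ring-B ether, via spiro epoxy ether 13 (not isolated)
Conditions: DMDO (1.05 equiv), CH2Cl2/acetone, −78 °C; volatiles removed below −20 °C; AlMe3 (3 equiv), CH2Cl2, −78 → −20 °C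
Reagents that add atoms: dimethyldioxirane, CC1(C)OO1; trimethylaluminium, C[Al](C)C
Why: DMDO should epoxidise the electron-rich enol ether far faster than C6=C7 and from the peripheral face of ring B, turned away from the C8–C9 bridge and the axial C11 methyl; AlMe3 then opens epoxy ether 13 at the acetal carbon C3 and returns methyl to the face the oxygen leaves (enol-ether epoxidation/trialkylaluminium opening, as used for angular methyl ethers), which sets C3 as R with its methyl anti to the C11 methyl.

Step 10
Reactants: 14 primary alcohol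
Product: 15 (3R)-3-formyl-3-methyl ring-B ether
Conditions: Dess–Martin periodinane, NaHCO3, CH2Cl2, 0 °C → rt
Reagents that add atoms: none
Why: Dess–Martin oxidation of the neopentyl primary alcohol under buffered conditions gives the aldehyde; C3 is quaternary and cannot epimerise.

Step 11
Reactants: 15 aldehyde
Product: 16 (3R,6E,10S,11S,14S)-14-bromo-3,11-epoxy-10,15-cyclophyta-1,6-diene
Conditions: Ph3PCH3Br, KN(SiMe3)2, THF, 0 °C; then 15, 0 °C → rt
Reagents that add atoms: methyltriphenylphosphonium bromide, C[P+](c1ccccc1)(c1ccccc1)c1ccccc1.[Br-]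
Why: Wittig methylenation with Ph3P=CH2 converts the hindered α-alkoxy aldehyde, which has no enolisable hydrogen, into the C1=C2 vinyl group.

Step 12
Reactants: 16 diene ether
Product: 17 (3R,6S,7S,10S,11S,14S)-14-bromo-3,11:6,7-diepoxy-10,15-cyclophyt-1-ene (target)
Conditions: L-fructose-derived Shi ketone (30 mol %), KHSO5 (as Oxone), K2CO3, Bu4NHSO4, MeCN/(MeO)2CH2, aq. Na2B4O7 buffer (pH 10.5), 0 °C
Reagents that add atoms: potassium peroxymonosulfate, [K+].[O-]S(=O)(=O)OO
Why: Shi epoxidation: the dioxirane from the L-fructose-derived ketone should transfer oxygen through a spiro transition state to the face of the E-trisubstituted C6=C7 alkene that gives the (6S,7S) trans-epoxide (syn addition keeps C5 and C8 trans), while the monosubstituted vinyl group is not attacked and the basic buffer protects the di-tertiary ether and the epoxide.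

## Compound list

1 | geranylacetone, (5E)-6,10-dimethylundeca-5,9-dien-2-one | CC(C)=CCC/C(C)=C/CCC(C)=O | starting material
2 | (4aS,6S,8aS)-6-bromo-2,5,5,8a-tetramethyl-4a,5,6,7,8,8a-hexahydro-4H-chromene (bicyclic bromo enol ether) | CC1=CC[C@H]2C(C)(C)[C@@H](Br)CC[C@]2(C)O1 | intermediate (not isolated)
3 | 4-[(1S,3S,6S)-3-bromo-6-hydroxy-2,2,6-trimethylcyclohexyl]butan-2-one | CC(=O)CC[C@H]1C(C)(C)[C@@H](Br)CC[C@]1(C)O | intermediate
4 | triethyl phosphonoacetate | CCOC(=O)CP(=O)(OCC)OCC | starting material
5 | ethyl (2E)-5-[(1S,3S,6S)-3-bromo-6-hydroxy-2,2,6-trimethylcyclohexyl]-3-methylpent-2-enoate | CCOC(=O)/C=C(C)/CC[C@H]1C(C)(C)[C@@H](Br)CC[C@]1(C)O | intermediate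
6 | (1S,2S,4S)-4-bromo-2-[(3E)-5-hydroxy-3-methylpent-3-en-1-yl]-1,3,3-trimethylcyclohexan-1-ol | OC/C=C(C)/CC[C@H]1C(C)(C)[C@@H](Br)CC[C@]1(C)O | intermediate
7 | (2E)-5-[(1S,3S,6S)-3-bromo-6-hydroxy-2,2,6-trimethylcyclohexyl]-3-methylpent-2-en-1-yl methyl carbonate | COC(=O)OC/C=C(C)/CC[C@H]1C(C)(C)[C@@H](Br)CC[C@]1(C)O | intermediate
8 | (phenylsulfonyl)acetic acid | OC(=O)CS(=O)(=O)c1ccccc1 | starting material
9 | (1S,2S,4S)-4-bromo-2-[(3E)-5-(methoxycarbonyloxy)-3-methylpent-3-en-1-yl]-1,3,3-trimethylcyclohexyl (phenylsulfonyl)acetate | COC(=O)OC/C=C(C)/CC[C@H]1C(C)(C)[C@@H](Br)CC[C@]1(C)OC(=O)CS(=O)(=O)c1ccccc1 | intermediate (key-step precursor)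
10 | ten-membered ring-B lactone O–C3(=O)–C4H(SO2Ph)–C5–C6=C7(CH3)–C8–C9–C10–C11, trans-fused to ring A (6E,10S,11S,14S; C4 epimers) | O=C1C(S(=O)(=O)c3ccccc3)C/C=C(C)/CC[C@H]2C(C)(C)[C@@H](Br)CC[C@]2(C)O1 | intermediate (key-step product)
11 | ten-membered ring-B lactone with C4H2 (6E,10S,11S,14S) | O=C1CC/C=C(C)/CC[C@H]2C(C)(C)[C@@H](Br)CC[C@]2(C)O1 | intermediate
12 | exocyclic enol ether, C3=CH2 on ring B (6E,10S,11S,14S) | C=C1CC/C=C(C)/CC[C@H]2C(C)(C)[C@@H](Br)CC[C@]2(C)O1 | intermediate
13 | spiro epoxy ether, oxirane on C3 with its oxygen on the face anti to the C11 methyl | C1O[C@@]12CC/C=C(C)/CC[C@H]3C(C)(C)[C@@H](Br)CC[C@]3(C)O2 | intermediate (not isolated)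
14 | (3R)-3-(hydroxymethyl)-3-methyl ring-B ether (6E,10S,11S,14S) | OC[C@@]1(C)CC/C=C(C)/CC[C@H]2C(C)(C)[C@@H](Br)CC[C@]2(C)O1 | intermediate
15 | (3R)-3-formyl-3-methyl ring-B ether (6E,10S,11S,14S) | O=C[C@@]1(C)CC/C=C(C)/CC[C@H]2C(C)(C)[C@@H](Br)CC[C@]2(C)O1 | intermediate
16 | (3R,6E,10S,11S,14S)-14-bromo-3,11-epoxy-10,15-cyclophyta-1,6-diene | C=C[C@@]1(C)CC/C=C(C)/CC[C@H]2C(C)(C)[C@@H](Br)CC[C@]2(C)O1 | intermediate
17 | (3R,6S,7S,10S,11S,14S)-14-bromo-3,11:6,7-diepoxy-10,15-cyclophyt-1-ene | C=C[C@@]1(C)CC[C@@H]2O[C@@]2(C)CC[C@H]2C(C)(C)[C@@H](Br)CC[C@]2(C)O1 | target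

## Step count and risks

Total steps: 12. Longest linear sequence: 12 steps, from geranylacetone 1.

Steps most likely to fail:

1. Step 1 (Proposed new method). The transfer of Br+ to C14=C15 may show weak enantiofacial discrimination, because the ketone can compete for the acidic site of the catalyst, or proton-initiated cyclisation may compete. The fallback sets out from 1 and uses resolution in place of asymmetric catalysis. TBCO (2,4,4,6-tetrabromocyclohexa-2,5-dienone) in MeNO2, the known racemic bromonium cyclisation of geranylacetone, should give the racemic bicyclic bromo enol ether F1. Dilute aq. HCl in THF hydrolyses it to the racemic hydroxy ketone F2, which is resolved by preparative HPLC on a polysaccharide chiral stationary phase. The (1S,3S,6S) enantiomer is 3, where the route is rejoined.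

2. Step 6. Intermolecular alkylation may outrun ring closure and give oligomers, or the allyl complex may lose a β-hydrogen to a diene before the hindered carbanion reaches C5. The fallback sets out from diol 6 and closes the same C4–C5 bond by direct SN2 alkylation without palladium. MsCl, LiCl and 2,4,6-collidine in DMF convert the primary allylic alcohol into the (1S,2S,4S) E allylic chloride F3. DCC/DMAP esterification with 8 gives the chloro (phenylsulfonyl)acetate F4. Cs2CO3 with catalytic NaI in MeCN at high dilution then alkylates the sulfonylacetate carbanion intramolecularly, a known way to close medium and large rings with allylic halides, and returns to the route at 10.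

3. Step 9. Oxygen may be delivered to the other face of the exocyclic enol ether, which would lead to the C3 epimer, or the tertiary C11–O bond may heterolyse once the epoxy ether has opened to the oxocarbenium aluminate, which would fragment ring B. The fallback sets out from 12 and reverses the roles of the two C3 substituents. Benzenesulfinic acid in CH2Cl2 at −20 °C adds across the enol ether to give the 3-methyl-3-(phenylsulfonyl) ring-B ether F5. CH2=CHMgBr/ZnBr2 in THF then displaces the sulfone (known substitution of 2-sulfonyl cyclic ethers by organozinc reagents). The C3 methyl now comes from protonation and vinyl enters last, so the same facial preference gives the opposite C3 configuration, under a milder zinc Lewis acid than AlMe3. This sequence returns to the route at 16.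

## Further compounds

F1 | step 1 | racemic bicyclic bromo enol ether (racemate of 2) | CC1=CC[C@H]2C(C)(C)[C@@H](Br)CC[C@]2(C)O1.CC1=CC[C@@H]2C(C)(C)[C@H](Br)CC[C@@]2(C)O1
F2 | step 1 | racemic 4-(3-bromo-6-hydroxy-2,2,6-trimethylcyclohexyl)butan-2-one (racemate of 3) | CC(=O)CC[C@H]1C(C)(C)[C@@H](Br)CC[C@]1(C)O.CC(=O)CC[C@@H]1C(C)(C)[C@H](Br)CC[C@@]1(C)O
F3 | step 6 | (1S,2S,4S)-4-bromo-2-[(3E)-5-chloro-3-methylpent-3-en-1-yl]-1,3,3-trimethylcyclohexan-1-ol | ClC/C=C(C)/CC[C@H]1C(C)(C)[C@@H](Br)CC[C@]1(C)O
F4 | step 6 | (1S,2S,4S)-4-bromo-2-[(3E)-5-chloro-3-methylpent-3-en-1-yl]-1,3,3-trimethylcyclohexyl (phenylsulfonyl)acetate | ClC/C=C(C)/CC[C@H]1C(C)(C)[C@@H](Br)CC[C@]1(C)OC(=O)CS(=O)(=O)c1ccccc1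
F5 | step 9 | 3-methyl-3-(phenylsulfonyl) ring-B ether (6E,10S,11S,14S; C3 epimers) | CC1(S(=O)(=O)c3ccccc3)CC/C=C(C)/CC[C@H]2C(C)(C)[C@@H](Br)CC[C@]2(C)O1
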